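The earlier runs and the new flask stem from a simulated flask with made-up constants, noise included.

Ends and transfer agent race each other.

| setting | ash | Wednesday's | Thursday's | Saturday's | Tuesday's |
|---|---|---|---|---|---|
| free monomer | 0.30 M | 0.30 M | 0.30 M | 0.30 M | 0.30 M |
| transfer agent | 0.012 M | 0.0120 M | 0.0250 M | 0.0500 M | 0.100 M |
| protic impurity | 0.022 M | 0.0150 M | 0.0150 M | 0.0150 M | 0.0150 M |
| initiator | 30 mM | 30 mM | 30 mM | 30 mM | 30 mM |
| remark | run made earlier |  |  |  |  |
| time |  | 12 h | 12 h | 12 h | 12 h |

- ash (time / h: monomer in chains / %, free monomer / %): 0.500: 6.5, 90.0; 1.33: 13.3, 80.4; 2.50: 20.8, 72.0; 4.00: 28.4, 63.4

(standard deviation of a reading: 0.5 percentage points)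

- the earlier runs were read with a standard deviation of 0.5 percentage points
- what may be going on: protic impurity + free monomer -> quenched substrate; free monomer + living end -> monomer in chains + living end; free monomer + initiator -> living end + monomer in chains; living end + transfer agent -> dead chain
- "hardly changes" means that all values lie within two and a half points (for a concentration: within two and a half percent of the largest)
- no earlier run changes the charge of transfer agent; that part of a forecast is a guess
- no earlier run changes the charge of protic impurity; that part of a forecast is a guess

1. amount of monomer in chains at the end, in percent of the free monomer charged for Wednesday's, Thursday's, Saturday's, Tuesday's, in this order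
2. the shape of the row from first to last (falls all the way / hardly changes / rises, then falls / rises all the way / falls, then rises)

In the first instants of the ash run, free monomer disappears faster than chains gain it. The gap reaches 8.2 percentage points at 4.00 h, close to the 7.33% that the protic impurity charge would quench one for one. Initiator is taken to add 10.0% to the chains while forming one living end each. Growth in the ash run therefore starts from about 82.7% of the charged free monomer, and in the new flasks from 85.0%.

In the middle of the run, two steps remain. Living ends consume free monomer and die on transfer agent, so ends minus transfer agent stays constant. Both logarithms fall in proportion to the living end, which therefore cancels: the fraction of free monomer left in the growth stage equals the fraction of transfer agent left, raised to a fixed power. That power is the transfer ratio, growth constant over transfer constant.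

The ash run yields it as a rough reading. Chain gain per free monomer is 0.0841 h⁻¹, then 0.0748 h⁻¹, at logarithmic falls of 0.0815 and 0.200. A straight line back to zero fall gives 0.0905 h⁻¹ for the full charge of ends. The later rate then implies 0.00680 M of transfer agent left, so the ratio is 0.352. Transfer against a full charge of ends runs at 0.257 h⁻¹.

Toward the end, the quotient of transfer agent over living end changes exponentially, which gives the agent left at 12 h. The reckoning, a guess across untested charges, gives 57.1%, 46.9%, 31.7% and 20.0%, so the row falls all the way. In Saturday's and Tuesday's flasks, ends are the limiting reagent.

The forecast differs from this from Thursday's on, standing lower with 57%, 31%, 14%, 12% and falls all the way; for Saturday's and Tuesday's flasks its ground is that “transfer agent exceeds initiator, so all ends die”.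

The flasks give 55.6%, 44.2%, 28.4% and 18.3%: the row falls all the way.

    protic impurity + free monomer → quenched substrate (k = 0.00184 L mol⁻¹ s⁻¹)
    free monomer + living end → monomer in chains + living end, rate k2*[living end]*[free monomer] (k = 8.78 × 10⁻⁴ L mol⁻¹ s⁻¹)
    free monomer + initiator → living end + monomer in chains (k = 0.00125 L mol⁻¹ s⁻¹)
    living end + transfer agent → dead chain (kL = 0.00317 L mol⁻¹ s⁻¹)

In Wednesday's flask, a living end facing transfer agent alone, with the other concentrations as charged, has a half-life of 5.1 h, shorter than the 12 h of the run, yet at the end 6.4% of the agent remains beside 0.0188 M of living end. Through the transfer ratio, that remainder gives free monomer 32.3% against the simulated 39.4%, and the 70% of transfer agent left in Tuesday's flask gives 75.0% against the simulated 76.7%.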